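The route never couples at the crowded C4–N1' junction; ring B is grown on an aniline nitrogen instead. A Paal–Knorr condensation of 2-bromo-4-methoxy-5-nitroaniline with 2-(2-oxoethyl)cyclohexane-1,3-dione creates N1'–C2' and N1'–C7a' in one operation and gives a 1-aryl-4-oxotetrahydroindole. The feature exploited is the substitution pattern of ring B: Br at C2' and C5' but H at C3'. The surviving C4' ketone sends bromine to the free pyrrole α-carbon C2' and to the enolisable C5'. It is then removed by reduction, dehydration and dehydrogenation. The nitro group, ortho to OMe, becomes N1 of ring A by Bartoli annulation, and C3 is brominated last.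

Key step: step 4

Assumption: the target SMILES carries no stereodescriptor, so the hindered C4–N1' axis is built without control and all axially chiral compounds are racemic. Unprimed locants refer to ring A (the N–H indole) and primed locants to ring B (the N-linked indole).

Step 1
Reactants: 1 4-methoxy-3-nitroaniline
Product: 2 2-bromo-4-methoxy-5-nitroaniline
Conditions: NBS (1.0 equiv), MeCN, 0 °C to rt, dark
Reagents that add atoms: N-bromosuccinimide, O=C1CCC(=O)N1Br
Why: Electrophilic aromatic bromination follows the amino group, whose para carbon carries OMe and whose second ortho carbon is wedged between NH2 and NO2, so only the open ortho C–H should be substituted.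

Step 2
Reactants: 3 cyclohexane-1,3-dione; 4 allyl bromide
Product: 5 2-allylcyclohexane-1,3-dione
Conditions: KOH (1.0 equiv), Cu powder (cat.), H2O, 0 °C to rt
Reagents that add atoms: none
Why: C-alkylation of the stabilised 1,3-dione enolate with a soft allylic halide in water, where hydrogen bonding masks the enolate oxygens, is the classical entry to 2-allyl-1,3-diones, and one equivalent of halide limits double allylation.

Step 3
Reactants: 5 2-allylcyclohexane-1,3-dione
Product: 7 2-(2-oxoethyl)cyclohexane-1,3-dione, via secondary ozonide 6 (not isolated)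
Conditions: O3, CH2Cl2, −78 °C (Sudan Red 7B end point); then Me2S (5 equiv), −78 °C to rt; used crude
Reagents that add atoms: ozone, [O-][O+]=O
Why: In this ozonolysis with reductive work-up the isolated terminal alkene adds ozone faster than the hydrogen-bonded, acceptor-substituted enol C=C of the dione, the dye end point prevents an overdose, and Me2S reduces ozonide 6 to the aldehyde, which equilibrates with its enol lactol and is therefore taken on without storage.

Step 4
Reactants: 2 2-bromo-4-methoxy-5-nitroaniline; 7 2-(2-oxoethyl)cyclohexane-1,3-dione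
Product: 10 1-(2-bromo-4-methoxy-5-nitrophenyl)-1,5,6,7-tetrahydro-4H-indol-4-one, via enaminone aldehyde 8 (not isolated), via cyclic hemiaminal 9 (not isolated)
Conditions: 2 (1.0 equiv), 7 (1.5 equiv, in portions), AcOH, 90 °C
Reagents that add atoms: none
Why: This is a Paal–Knorr pyrrole synthesis, a reaction type established for 2-(2-oxoalkyl)cyclohexane-1,3-diones and primary amines: in acetic acid the aniline adds to one ring carbonyl and loses water to give vinylogous amide 8 (bond N1'–C7a'). The N–H of 8 then attacks the side-chain aldehyde in a 5-exo-trig closure (bond N1'–C2') to hemiaminal 9, and a second loss of water aromatises the new five-membered ring; if the imine of the aldehyde forms first, closure onto the ring ketone is again 5-exo-trig and ends at the same product. No stereocentre survives, because the carbinol carbon of 9 becomes sp2. Constitutional selectivity is built into 7: a mirror plane interchanges its two ring carbonyls, and the aldehyde carbon stands in a 1,4-relationship to either of them, the only spacing from which a pyrrole can arise. The selectivity that has to be won is nitrogen against oxygen closure, since the enol oxygen can cyclise onto the aldehyde to a furan; the para-methoxy group keeps the amine nucleophilic, the weak acid leaves it unprotonated, and the inexpensive aldehyde is fed in portions and in excess so that it always meets free amine. The ortho bromine slows a condensation of this kind far less than it would hamper a metal-catalysed N-arylation at a carbon flanked on both sides.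

Step 5
Reactants: 10 1-(2-bromo-4-methoxy-5-nitrophenyl)-1,5,6,7-tetrahydro-4H-indol-4-one
Product: 11 2-bromo-1-(2-bromo-4-methoxy-5-nitrophenyl)-1,5,6,7-tetrahydro-4H-indol-4-one
Conditions: NBS (1.0 equiv), DMF, 0 °C to rt, dark
Reagents that add atoms: N-bromosuccinimide, O=C1CCC(=O)N1Br
Why: In this electrophilic bromination of a 3-acylpyrrole the carbonyl on C3a' deactivates the neighbouring C3', so the only free α-carbon C2' should react, while the nitro-substituted aryl ring is too electron-poor to compete and ionic conditions in the dark avoid attack on the CH2 groups.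

Step 6
Reactants: 11 2-bromo-1-(2-bromo-4-methoxy-5-nitrophenyl)-1,5,6,7-tetrahydro-4H-indol-4-one
Product: 12 2,5-dibromo-1-(2-bromo-4-methoxy-5-nitrophenyl)-1,5,6,7-tetrahydro-4H-indol-4-one
Conditions: CuBr2 (2.1 equiv), EtOAc/CHCl3 1:1, reflux
Reagents that add atoms: CuBr2 (copper dibromide), [Cu+2].[Br-].[Br-]
Why: Heterogeneous α-bromination of a ketone with CuBr2 runs through the metal-bound enol, C5' is the only enolisable carbon, and the pyrrole ring, now deactivated by both the acyl group and C2'–Br, should resist attack at C3' and acid-induced bromine migration; the C5' stereocentre forms without control and is erased in step 8.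

Step 7
Reactants: 12 2,5-dibromo-1-(2-bromo-4-methoxy-5-nitrophenyl)-1,5,6,7-tetrahydro-4H-indol-4-one
Product: 13 2,5-dibromo-1-(2-bromo-4-methoxy-5-nitrophenyl)-4,5,6,7-tetrahydro-1H-indol-4-ol
Conditions: NaBH4 (1.2 equiv), CeCl3·7H2O (1.0 equiv), MeOH/THF, −20 to 0 °C; aq NH4Cl
Reagents that add atoms: none
Why: In this Luche-type 1,2-reduction the Lewis acid offsets the vinylogous-amide character of the C4' carbonyl, the α-bromine raises its electrophilicity, the nitro group and the C–Br bonds are inert to borohydride, and the near-neutral medium prevents epoxide closure; C4' forms as a mixture of diastereomers that converge in step 8.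

Step 8
Reactants: 13 2,5-dibromo-1-(2-bromo-4-methoxy-5-nitrophenyl)-4,5,6,7-tetrahydro-1H-indol-4-ol
Product: 15 2,5-dibromo-1-(2-bromo-4-methoxy-5-nitrophenyl)-1H-indole, via 6,7-dihydroindole 14 (not isolated)
Conditions: PPTS (20 mol%), 4 Å MS, toluene, 80 °C; once 13 is consumed, DDQ (1.2 equiv), rt to 60 °C
Reagents that add atoms: none
Why: E1 dehydration through the pyrrole-stabilised C4' cation gives the C4'=C5' vinyl bromide, as in the well-known 2-bromo-1-tetralol series. The weak acid spares the now electron-rich 2-bromopyrrole, and immediate DDQ dehydrogenation of C6'–C7' is driven by indole aromaticity and cannot expel the vinylic bromine.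

Step 9
Reactants: 15 2,5-dibromo-1-(2-bromo-4-methoxy-5-nitrophenyl)-1H-indole
Product: 16 5-bromo-4-(2,5-dibromo-1H-indol-1-yl)-7-methoxy-1H-indole
Conditions: vinylMgBr (1.0 M in THF, 3.5 equiv), THF, −45 °C; sat. aq NH4Cl
Reagents that add atoms: vinylmagnesium bromide, C=C[Mg]Br
Why: In the Bartoli indole synthesis the ortho methoxy group supplies the steric push the reaction needs, the [3,3]-sigmatropic shift can end only at the single free ortho C–H (the future C3a), and aryl bromides survive the vinyl Grignard reagent at this temperature, as the routine use of the reaction on bromonitroarenes shows.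

Step 10
Reactants: 16 5-bromo-4-(2,5-dibromo-1H-indol-1-yl)-7-methoxy-1H-indole
Product: 17 3,5-dibromo-4-(2,5-dibromo-1H-indol-1-yl)-7-methoxy-1H-indole
Conditions: NBS (1.0 equiv), DMF, −40 to 0 °C, dark
Reagents that add atoms: N-bromosuccinimide, O=C1CCC(=O)N1Br
Why: Electrophilic substitution should pick the most nucleophilic carbon, C3 of the N–H, methoxy-bearing ring A, because C3' of ring B is deactivated by the adjacent C2'–Br, by C5'–Br and by the N-aryl group, so one equivalent of NBS at low temperature should stop at the target.

Compound list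
1 | 4-methoxy-3-nitroaniline | COc1ccc(N)cc1[N+](=O)[O-] | starting material
2 | 2-bromo-4-methoxy-5-nitroaniline | COc1cc(Br)c(N)cc1[N+](=O)[O-] | intermediate
3 | cyclohexane-1,3-dione | O=C1CCCC(=O)C1 | starting material
4 | allyl bromide | C=CCBr | starting material
5 | 2-allylcyclohexane-1,3-dione | C=CCC1C(=O)CCCC1=O | intermediate
6 | secondary ozonide, 2-[(1,2,4-trioxolan-3-yl)methyl]cyclohexane-1,3-dione (racemic, not isolated) | O=C1CCCC(=O)C1CC1OCOO1 | intermediate
7 | 2-(2-oxoethyl)cyclohexane-1,3-dione | O=CCC1C(=O)CCCC1=O | intermediate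
8 | enaminone aldehyde, 2-{2-[(2-bromo-4-methoxy-5-nitrophenyl)amino]-6-oxocyclohex-1-en-1-yl}acetaldehyde (not isolated) | COc1cc(Br)c(NC2=C(CC=O)C(=O)CCC2)cc1[N+](=O)[O-] | intermediate
9 | cyclic hemiaminal, 1-(2-bromo-4-methoxy-5-nitrophenyl)-2-hydroxy-1,2,3,5,6,7-hexahydro-4H-indol-4-one (racemic, not isolated) | COc1cc(Br)c(N2C(O)CC3=C2CCCC3=O)cc1[N+](=O)[O-] | intermediate
10 | 1-(2-bromo-4-methoxy-5-nitrophenyl)-1,5,6,7-tetrahydro-4H-indol-4-one | COc1cc(Br)c(-n2ccc3c2CCCC3=O)cc1[N+](=O)[O-] | intermediate
11 | 2-bromo-1-(2-bromo-4-methoxy-5-nitrophenyl)-1,5,6,7-tetrahydro-4H-indol-4-one | COc1cc(Br)c(-n2c(Br)cc3c2CCCC3=O)cc1[N+](=O)[O-] | intermediate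
12 | 2,5-dibromo-1-(2-bromo-4-methoxy-5-nitrophenyl)-1,5,6,7-tetrahydro-4H-indol-4-one (C5' uncontrolled) | COc1cc(Br)c(-n2c(Br)cc3c2CCC(Br)C3=O)cc1[N+](=O)[O-] | intermediate
13 | 2,5-dibromo-1-(2-bromo-4-methoxy-5-nitrophenyl)-4,5,6,7-tetrahydro-1H-indol-4-ol (mixture of diastereomers) | COc1cc(Br)c(-n2c(Br)cc3c2CCC(Br)C3O)cc1[N+](=O)[O-] | intermediate
14 | 2,5-dibromo-1-(2-bromo-4-methoxy-5-nitrophenyl)-6,7-dihydro-1H-indole (not isolated) | COc1cc(Br)c(-n2c(Br)cc3c2CCC(Br)=C3)cc1[N+](=O)[O-] | intermediate
15 | 2,5-dibromo-1-(2-bromo-4-methoxy-5-nitrophenyl)-1H-indole | COc1cc(Br)c(-n2c(Br)cc3cc(Br)ccc32)cc1[N+](=O)[O-] | intermediate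
16 | 5-bromo-4-(2,5-dibromo-1H-indol-1-yl)-7-methoxy-1H-indole | COc1cc(Br)c(-n2c(Br)cc3cc(Br)ccc32)c2cc[nH]c12 | intermediate
17 | 3,5-dibromo-4-(2,5-dibromo-1H-indol-1-yl)-7-methoxy-1H-indole (CNP0191258.0, racemic axis) | COc1cc(Br)c(-n2c(Br)cc3cc(Br)ccc32)c2c(Br)c[nH]c12 | target

Total step count: 10
Longest linear sequence: 9 steps (steps 2 to 10, from 3 to 17)

Steps most likely to fail

Step 9. The Grignard reagent may be spent in plain reduction of the nitro group. The sigmatropic shift also has to end next to the bulky N-indolyl substituent, so conversion into the indole may be poor. The fallback sets out from 15 and comes back at 16.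
- Fe powder and NH4Cl in aqueous EtOH at 70 °C reduce the nitro group to 4-bromo-5-(2,5-dibromo-1H-indol-1-yl)-2-methoxyaniline F1.
- NIS in DMF at 0 °C iodinates the only open position ortho to NH2 and gives 4-bromo-3-(2,5-dibromo-1H-indol-1-yl)-2-iodo-6-methoxyaniline F2.
- Sonogashira coupling with trimethylsilylacetylene (PdCl2(PPh3)2, CuI, Et3N, rt) addresses the C–I bond ahead of the three C–Br bonds and gives 4-bromo-3-(2,5-dibromo-1H-indol-1-yl)-6-methoxy-2-[(trimethylsilyl)ethynyl]aniline F3.
- TBAF in refluxing THF removes silicon to give 4-bromo-3-(2,5-dibromo-1H-indol-1-yl)-2-ethynyl-6-methoxyaniline F4, which closes in the same flask to 16 by 5-endo-dig attack of nitrogen.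

Step 4. Closure through the enol oxygen may outrun the attack of the weakly basic, ortho-hindered amine, so that the aldehyde is consumed without taking up nitrogen. The fallback sets out from 2 and 3 and comes back at 10. It fixes the nitrogen on the six-membered ring before any aldehyde is present.
- Condensation of 2 with 3 (pTsOH cat., toluene, Dean–Stark) gives 3-[(2-bromo-4-methoxy-5-nitrophenyl)amino]cyclohex-2-en-1-one F5.
- A Hantzsch-type annulation with aqueous chloroacetaldehyde (NaOAc, EtOH, 70 °C) joins the enaminone α-carbon to the aldehyde carbon and the nitrogen to the CH2Cl carbon, and loss of water gives 10.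
- Steps 2 and 3 are then not needed.

Step 10. Site selectivity between the two indole β-carbons may be lost, or ring A may be brominated a second time. The fallback sets out from 16 and comes back at 17. It tells the two rings apart by acidity instead of nucleophilicity.
- NaH (1.05 equiv) in THF at 0 °C removes the only acidic proton, N1–H of ring A, and gives sodium 5-bromo-4-(2,5-dibromo-1H-indol-1-yl)-7-methoxyindol-1-ide F6.
- At −78 °C this anion takes up bromine at C3 from 1,2-dibromo-1,1,2,2-tetrachloroethane. That donor reacts only by halophilic attack of anions and leaves the neutral ring B untouched.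
- Aqueous work-up then gives 17.

Further compounds
F1 | step 9 | 4-bromo-5-(2,5-dibromo-1H-indol-1-yl)-2-methoxyaniline | COc1cc(Br)c(-n2c(Br)cc3cc(Br)ccc32)cc1N
F2 | step 9 | 4-bromo-3-(2,5-dibromo-1H-indol-1-yl)-2-iodo-6-methoxyaniline | COc1cc(Br)c(-n2c(Br)cc3cc(Br)ccc32)c(I)c1N
F3 | step 9 | 4-bromo-3-(2,5-dibromo-1H-indol-1-yl)-6-methoxy-2-[(trimethylsilyl)ethynyl]aniline | COc1cc(Br)c(-n2c(Br)cc3cc(Br)ccc32)c(C#C[Si](C)(C)C)c1N
F4 | step 9 | 4-bromo-3-(2,5-dibromo-1H-indol-1-yl)-2-ethynyl-6-methoxyaniline | COc1cc(Br)c(-n2c(Br)cc3cc(Br)ccc32)c(C#C)c1N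
F5 | step 4 | 3-[(2-bromo-4-methoxy-5-nitrophenyl)amino]cyclohex-2-en-1-one | COc1cc(Br)c(NC2=CC(=O)CCC2)cc1[N+](=O)[O-]
F6 | step 10 | sodium 5-bromo-4-(2,5-dibromo-1H-indol-1-yl)-7-methoxyindol-1-ide | COc1cc(Br)c(-n2c(Br)cc3cc(Br)ccc32)c2cc[n-]c12.[Na+]
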